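**Plan**

1. Retrosynthetic cuts, in order: C9–OH (allylic C–H oxidation), the C6–O ester bond, C6–H (directed ketone reduction), C4–isopropyl (carbonyl addition), then the two bonds that hold the cyclopentane on the seven-membered ring, C4–C5 (Dieckmann) and C1–C2 (conjugate addition). This leaves 3,6-dimethylcyclohepta-2,6-dien-1-one and a three-carbon ester homoenolate.
2. Enabling feature: in the seven-membered ring, C6 lies between C5–C1(CH3) and C7=C8(CH3), so both methyl-bearing ring carbons are β to the C6 oxygen (a latent C2v-symmetric cross-conjugated dienone). C4 and C6 are 1,3-dioxygenated across the ring-fusion carbon C5 (a latent 1,3-diketone), so C1–C2 and C4–C5 are the β- and α-bonds of that dienone.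
3. Forward order: the seven-membered ring is taken intact from cycloheptanone (steps 1–3); the cyclopentane is closed last, in step 4, by a desymmetrising enantioselective conjugate addition followed by Dieckmann condensation; then isopropyl addition, ketone reduction, acylation and C9 hydroxylation.
4. Stereochemistry: C1 from the chiral copper catalyst; C4 by addition anti to the C1 methyl; C5 by protonation of the C5=C6 enolate (trans fusion, hydrogen-bonded ketol); C6 by hydroxyl-directed hydride delivery; C9 by SeO2 oxidation anti to the C6 ester.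
5. Locants in the text are daucane numbers (C1, C2, C3, C4, C5, C6, C7, C8, C9, C10 = C8a, C1, C2, C3, C3a, C4, C5, C6, C7, C8 of the azulene names); β is the face of the C1 methyl group.

Key step: step 4

Remark: the antipode of the chiral NHC ligand in step 4 is the one that forms the quaternary carbon of 9 with the (S) configuration.

**Step 1**
Reactants: 1 cycloheptanone
Product: 2 cyclohepta-2,6-dien-1-one
Conditions: IBX (2.5 equiv), DMSO/fluorobenzene, 75 °C
Reagents that add atoms: none
Why: IBX-mediated α,β-dehydrogenation of a ketone, run with enough oxidant to desaturate both α,β-positions and stopped by stoichiometry before the third dehydrogenation to tropone; no stereocentre is formed.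

**Step 2**
Reactants: 2 cyclohepta-2,6-dien-1-one
Product: 4 3-methylcyclohepta-2,6-dien-1-one, via dienol silyl ether 3 (not isolated)
Conditions: MeMgBr, CuBr·SMe2 (5 mol %), TMSCl, THF, −78 °C; then Pd(OAc)2 (10 mol %), O2 (1 atm), DMSO, rt
Reagents that add atoms: methylmagnesium bromide, C[Mg]Br
Why: Copper-catalysed conjugate addition with chlorosilane trapping adds one methyl (the silylated enolate cannot accept a second one), and Saegusa–Ito oxidation of the dienol silyl ether, whose palladium enolate has its only β-hydrogen on the methyl-bearing carbon, restores the enone on that side, so the transient stereocentre disappears.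

**Step 3**
Reactants: 4 3-methylcyclohepta-2,6-dien-1-one
Product: 6 3,6-dimethylcyclohepta-2,6-dien-1-one, via dienol silyl ether 5 (not isolated)
Conditions: MeMgBr, CuBr·SMe2 (5 mol %), TMSCl, THF, −78 °C; then Pd(OAc)2 (10 mol %), O2 (1 atm), DMSO, rt
Reagents that add atoms: methylmagnesium bromide, C[Mg]Br
Why: The same conjugate addition/Saegusa–Ito sequence is chemoselective for the unsubstituted enone arm, because organocopper reagents add much faster to a β-unsubstituted than to a β,β-disubstituted enone, and it should give the C2v-symmetric dienone.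

**Step 4**
Reactants: 6 3,6-dimethylcyclohepta-2,6-dien-1-one; 7 (1-ethoxycyclopropoxy)trimethylsilane
Product: 10 (8aS)-4-hydroxy-6,8a-dimethyl-2,7,8,8a-tetrahydroazulen-3(1H)-one, via zinc homoenolate 8 (not isolated), via dienol silyl ether 9 (not isolated)
Conditions: 7, ZnCl2 (0.55 equiv), Et2O, rt; then 6, (CuOTf)2·C6H6 (2.5 mol %), chiral sulfonate-bearing NHC–Ag complex (5 mol %, carbene source), Et2O/THF, −30 → 0 °C; then KOt-Bu (1.5 equiv), THF, 0 °C → rt; aq. NH4Cl
Reagents that add atoms: none
Why: Proposed new method: the zinc homoenolate 8 should transmetalate to the chiral NHC–copper(I) centre and add 1,4 to one of the two homotopic β-methyl enone arms of the C2v-symmetric dienone 6 (π-complex, copper(III) intermediate, reductive elimination), the chlorotrimethylsilane set free on forming 8 trapping the enolate as dienol silyl ether 9; tert-butoxide then unmasks the C5 enolate at exactly that position and its C-acylation by the tethered ester (Dieckmann condensation) closes the cyclopentane, the acidic 1,3-diketone being deprotonated and thereby withdrawn from the equilibrium. The closest known reaction types are the NHC–copper-catalysed enantioselective conjugate addition of dialkylzinc reagents to β-methyl cyclic enones (seven-membered rings included) that builds all-carbon quaternary centres, the copper-catalysed, chlorosilane-accelerated conjugate addition of zinc ester homoenolates, and conjugate addition/Dieckmann annulation; new is their combination with a carbonyl-chelated alkylzinc on a cross-conjugated dienone. The cyclopentane closes in the 5-exo-trig (enolexo) mode at the ester carbonyl. C1, the only stereocentre formed, is controlled by the catalyst, which selects one enantiotopic enone face, while C5 is deliberately left sp2 in the enolised diketone, because any closure onto C5 from a tether on C1 could only give the cis ring fusion. The step needs 1,4- over 1,2-addition and mono-addition, secured by the soft alkylcopper nucleophile and by the fact that after the first addition the second enone is part of a 2-silyloxy diene and no longer an acceptor. C- over O-acylation is secured by the five-membered transition state and the irreversible enolisation of the product.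

**Step 5**
Reactants: 10 (8aS)-4-hydroxy-6,8a-dimethyl-2,7,8,8a-tetrahydroazulen-3(1H)-one
Product: 11 (8aS)-6,8a-dimethyl-4-[(triethylsilyl)oxy]-2,7,8,8a-tetrahydroazulen-3(1H)-one
Conditions: TESOTf, Et3N, CH2Cl2, −78 → 0 °C
Reagents that add atoms: triethylsilyl trifluoromethanesulfonate, CC[Si](CC)(CC)OS(=O)(=O)C(F)(F)F
Why: O-Silylation of the enolised 1,3-diketone should place silicon on the C6 oxygen, because a 2-acylcyclopentanone enolises away from the five-membered ring (C5=C6 exocyclic to it and conjugated with C7=C8) and 1,5-silyl shifts let the O-silyl isomers settle to this vinylogous silyl ester, which leaves the C4 carbonyl as the only electrophilic site.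

**Step 6**
Reactants: 11 (8aS)-6,8a-dimethyl-4-[(triethylsilyl)oxy]-2,7,8,8a-tetrahydroazulen-3(1H)-one
Product: 13 (3R,3aR,8aS)-3-hydroxy-6,8a-dimethyl-3-(propan-2-yl)-2,3,3a,7,8,8a-hexahydroazulen-4(1H)-one, via carbinol silyl ether 12 (not isolated)
Conditions: i-PrMgCl, anhydrous CeCl3, THF, −78 °C; then TBAF, AcOH, THF, −78 → 0 °C; then DBU (0.2 equiv), CH2Cl2, rt
Reagents that add atoms: isopropylmagnesium chloride, CC(C)[Mg]Cl
Why: Organocerium 1,2-addition to the vinylogous silyl ester carbonyl (first stage of a Stork–Danheiser sequence) should occur anti to the pseudo-axial C1 methyl and set C4 (OH β, isopropyl α), and buffered fluoride desilylation, used instead of acid to avoid the Stork–Danheiser dehydration, releases the C5=C6 enolate, whose protonation anti to the C1 methyl gives the trans-fused ketol, which is also expected to be the C5 epimer favoured on DBU equilibration (enolisation only) because the C4 hydroxyl hydrogen-bonds to the C6 carbonyl and the isopropyl group is trans to C6.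

**Step 7**
Reactants: 13 (3R,3aR,8aS)-3-hydroxy-6,8a-dimethyl-3-(propan-2-yl)-2,3,3a,7,8,8a-hexahydroazulen-4(1H)-one
Product: 14 (3R,3aS,4S,8aS)-6,8a-dimethyl-3-(propan-2-yl)-1,2,3,3a,4,7,8,8a-octahydroazulene-3,4-diol
Conditions: Me4NBH(OAc)3, MeCN/AcOH (1:1), −20 °C
Reagents that add atoms: none
Why: Evans–Saksena hydroxyl-directed reduction: the C4 hydroxyl exchanges onto boron and delivers hydride through a six-membered transition state to the β face of the C6 carbonyl (1,2-reduction of the enone), which should give the 1,3-anti diol with the C6 hydroxyl α, cis to H-5.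

**Step 8**
Reactants: 14 (3R,3aS,4S,8aS)-6,8a-dimethyl-3-(propan-2-yl)-1,2,3,3a,4,7,8,8a-octahydroazulene-3,4-diol; 15 4-methoxybenzoyl chloride
Product: 16 (3R,3aS,4S,8aS)-3-hydroxy-6,8a-dimethyl-3-(propan-2-yl)-1,2,3,3a,4,7,8,8a-octahydroazulen-4-yl 4-methoxybenzoate
Conditions: DMAP, Et3N, CH2Cl2, 0 °C → rt
Reagents that add atoms: none
Why: DMAP-catalysed acyl transfer (Steglich-type catalysis) should esterify the secondary allylic C6 hydroxyl while the hindered tertiary C4 hydroxyl stays free; no stereocentre is touched.

**Step 9**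
Reactants: 16 (3R,3aS,4S,8aS)-3-hydroxy-6,8a-dimethyl-3-(propan-2-yl)-1,2,3,3a,4,7,8,8a-octahydroazulen-4-yl 4-methoxybenzoate
Product: 17 (3R,3aS,4S,7R,8aR)-3,7-dihydroxy-6,8a-dimethyl-3-(propan-2-yl)-1,2,3,3a,4,7,8,8a-octahydroazulen-4-yl 4-methoxybenzoate
Conditions: SeO2 (0.5 equiv), t-BuOOH (3 equiv), CH2Cl2, rt
Reagents that add atoms: tert-butyl hydroperoxide, CC(C)(C)OO
Why: Selenium dioxide allylic hydroxylation (ene reaction, then [2,3]-sigmatropic shift) oxidises the ring methylene C9 next to the more substituted alkene carbon C8, and since selenium should attack C7 on the β face, anti to the α C6 ester, and both pericyclic steps are suprafacial, the new hydroxyl is delivered β, trans to the ester.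

**Compound list**

1 | cycloheptanone | O=C1CCCCCC1 | starting material
2 | cyclohepta-2,6-dien-1-one | O=C1C=CCCC=C1 | intermediate
3 | trimethyl[(3-methylcyclohepta-1,6-dien-1-yl)oxy]silane (racemic) | CC1CCC=CC(O[Si](C)(C)C)=C1 | intermediate
4 | 3-methylcyclohepta-2,6-dien-1-one | CC1=CC(=O)C=CCC1 | intermediate
5 | trimethyl[(3,6-dimethylcyclohepta-1,6-dien-1-yl)oxy]silane (racemic) | CC1CCC(C)=CC(O[Si](C)(C)C)=C1 | intermediate
6 | 3,6-dimethylcyclohepta-2,6-dien-1-one | CC1=CC(=O)C=C(C)CC1 | intermediate
7 | (1-ethoxycyclopropoxy)trimethylsilane | CCOC1(CC1)O[Si](C)(C)C | starting material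
8 | bis(3-ethoxy-3-oxopropyl)zinc | CCOC(=O)CC[Zn]CCC(=O)OCC | intermediate
9 | ethyl 3-[(1S)-1,5-dimethyl-3-[(trimethylsilyl)oxy]cyclohepta-2,4-dien-1-yl]propanoate | CCOC(=O)CC[C@]1(C)CCC(C)=CC(O[Si](C)(C)C)=C1 | intermediate
10 | (8aS)-4-hydroxy-6,8a-dimethyl-2,7,8,8a-tetrahydroazulen-3(1H)-one (enol form of the bicyclic 1,3-diketone; C1 methyl β) | O=C1CC[C@]2(C)CCC(C)=CC(O)=C12 | intermediate
11 | (8aS)-6,8a-dimethyl-4-[(triethylsilyl)oxy]-2,7,8,8a-tetrahydroazulen-3(1H)-one | O=C1CC[C@]2(C)CCC(C)=CC(O[Si](CC)(CC)CC)=C12 | intermediate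
12 | (3R,8aS)-6,8a-dimethyl-3-(propan-2-yl)-4-[(triethylsilyl)oxy]-1,2,3,7,8,8a-hexahydroazulen-3-ol (C4 OH β, isopropyl α) | CC(C)[C@]1(O)CC[C@]2(C)CCC(C)=CC(O[Si](CC)(CC)CC)=C12 | intermediate
13 | (3R,3aR,8aS)-3-hydroxy-6,8a-dimethyl-3-(propan-2-yl)-2,3,3a,7,8,8a-hexahydroazulen-4(1H)-one (trans-fused, H-5 α) | O=C1C=C(C)CC[C@@]2(C)CC[C@@](O)(C(C)C)[C@H]12 | intermediate
14 | (3R,3aS,4S,8aS)-6,8a-dimethyl-3-(propan-2-yl)-1,2,3,3a,4,7,8,8a-octahydroazulene-3,4-diol (C6 OH α) | O[C@H]1C=C(C)CC[C@@]2(C)CC[C@@](O)(C(C)C)[C@H]12 | intermediate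
15 | 4-methoxybenzoyl chloride | COc1ccc(cc1)C(Cl)=O | starting material
16 | (3R,3aS,4S,8aS)-3-hydroxy-6,8a-dimethyl-3-(propan-2-yl)-1,2,3,3a,4,7,8,8a-octahydroazulen-4-yl 4-methoxybenzoate | COc1ccc(C(=O)O[C@H]2C=C(C)CC[C@@]3(C)CC[C@@](O)(C(C)C)[C@H]23)cc1 | intermediate
17 | (3R,3aS,4S,7R,8aR)-3,7-dihydroxy-6,8a-dimethyl-3-(propan-2-yl)-1,2,3,3a,4,7,8,8a-octahydroazulen-4-yl 4-methoxybenzoate | COc1ccc(C(=O)O[C@H]2C=C(C)[C@H](O)C[C@@]3(C)CC[C@@](O)(C(C)C)[C@H]23)cc1 | target

**Step count and risks**

Total step count: 9. Longest linear sequence: 9 steps (1 → 17); compounds 7 and 15 enter as purchased materials.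

Steps most likely to fail:

Step 4 (Proposed new method). Transfer of the carbonyl-chelated homoenolate from zinc to the chiral copper centre may be slow, and enantiotopic-face discrimination on the dienone may be insufficient. The fallback uses known reaction types only and sets out from 6. An NHC–copper-catalysed enantioselective conjugate addition of but-3-enylmagnesium bromide (Cu(OTf)2, chiral NHC precursor, Et2O, −30 °C) should give (6R)-6-(but-3-en-1-yl)-3,6-dimethylcyclohept-2-en-1-one F1. Ozonolysis limited to the electron-rich terminal alkene (O3, CH2Cl2/MeOH, −78 °C, dye end-point; Me2S) should give 3-[(1S)-1,5-dimethyl-3-oxocyclohept-4-en-1-yl]propanal F2. Pinnick oxidation should give 3-[(1S)-1,5-dimethyl-3-oxocyclohept-4-en-1-yl]propanoic acid F3, and alkylation with EtI/K2CO3 should give ethyl 3-[(1S)-1,5-dimethyl-3-oxocyclohept-4-en-1-yl]propanoate F4. Kinetic α′-deprotonation with LDA (2 equiv, THF, −78 → 0 °C) and Dieckmann condensation then return to the route at 10.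

Step 6. The secondary organometallic may reduce the hindered C4 carbonyl by β-hydride transfer or enolise it instead of adding; protonation at C5 is the second uncertainty, for which the DBU equilibration is built into the step. The fallback sets out from 11 and changes the nucleophile to one without β-hydrogen. Isopropenylmagnesium bromide/CeCl3 (THF, −78 °C) should give (3R,8aS)-6,8a-dimethyl-3-(prop-1-en-2-yl)-4-[(triethylsilyl)oxy]-1,2,3,7,8,8a-hexahydroazulen-3-ol F5, which is not isolated. Buffered TBAF/AcOH and DBU as in step 6 should give (3S,3aR,8aS)-3-hydroxy-6,8a-dimethyl-3-(prop-1-en-2-yl)-2,3,3a,7,8,8a-hexahydroazulen-4(1H)-one F6. Chemoselective hydrogenation of the 1,1-disubstituted alkene (H2, RhCl(PPh3)3, benzene, rt), which should leave the trisubstituted enone untouched, returns to the route at 13.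

Step 9. Facial selectivity at C9 may be poor, and the alcohol may be over-oxidised to the enone. The fallback sets out from 16 and replaces direct hydroxylation by oxidation to the ketone followed by substrate-controlled reduction. Allylic C–H oxidation (CrO3·3,5-dimethylpyrazole, CH2Cl2, −20 °C) should give (3R,3aS,4S,8aR)-3-hydroxy-6,8a-dimethyl-7-oxo-3-(propan-2-yl)-1,2,3,3a,4,7,8,8a-octahydroazulen-4-yl 4-methoxybenzoate F7. Luche reduction (NaBH4, CeCl3·7H2O, MeOH, −78 °C), with hydride arriving anti to the C1 methyl, should then give the 9β-alcohol and return to the route at 17.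

**Further compounds**

F1 | step 4 | (6R)-6-(but-3-en-1-yl)-3,6-dimethylcyclohept-2-en-1-one | C=CCC[C@]1(C)CCC(C)=CC(=O)C1
F2 | step 4 | 3-[(1S)-1,5-dimethyl-3-oxocyclohept-4-en-1-yl]propanal | O=CCC[C@]1(C)CCC(C)=CC(=O)C1
F3 | step 4 | 3-[(1S)-1,5-dimethyl-3-oxocyclohept-4-en-1-yl]propanoic acid | OC(=O)CC[C@]1(C)CCC(C)=CC(=O)C1
F4 | step 4 | ethyl 3-[(1S)-1,5-dimethyl-3-oxocyclohept-4-en-1-yl]propanoate | CCOC(=O)CC[C@]1(C)CCC(C)=CC(=O)C1
F5 | step 6 | (3R,8aS)-6,8a-dimethyl-3-(prop-1-en-2-yl)-4-[(triethylsilyl)oxy]-1,2,3,7,8,8a-hexahydroazulen-3-ol | CC(=C)[C@]1(O)CC[C@]2(C)CCC(C)=CC(O[Si](CC)(CC)CC)=C12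
F6 | step 6 | (3S,3aR,8aS)-3-hydroxy-6,8a-dimethyl-3-(prop-1-en-2-yl)-2,3,3a,7,8,8a-hexahydroazulen-4(1H)-one | O=C1C=C(C)CC[C@@]2(C)CC[C@@](O)(C(C)=C)[C@H]12
F7 | step 9 | (3R,3aS,4S,8aR)-3-hydroxy-6,8a-dimethyl-7-oxo-3-(propan-2-yl)-1,2,3,3a,4,7,8,8a-octahydroazulen-4-yl 4-methoxybenzoate | COc1ccc(C(=O)O[C@H]2C=C(C)C(=O)C[C@@]3(C)CC[C@@](O)(C(C)C)[C@H]23)cc1
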